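The route rests on cutting the C6–C7 bond. The key step is an intramolecular Nozaki–Hiyama–Kishi (Barbier) allylation: the allylchromium from a 3-(bromomethyl)-5,6-dihydropyran-2-one adds through C7 to the tethered C6 (Z)-enal, closing the ten-membered carbocycle (C1–C10), setting C6 and C7 and unveiling the C11=C13 methylene at once. It exploits the fact that C12 can be esterified by O9 as well as by O6: a temporary six-membered 9,12-lactone (O9, C9, C8, C7, C11, C12) fixes the allyl geometry and relays C8/C9 to C7, and a later acyl shift to O6 gives the five-membered lactone and frees O9 for acetylation. C8/C9 come from one catalytic anti-alkoxyallylboration.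

Key step: step 13

Remark: germacrane numbering is used throughout (C6 lactone carbinol, C7 ring-fusion carbon, C8 carbinol, C9 acetoxy carbon, C1=C10 and C4=C5 ring olefins, C11=C13 methylene, C12 lactone carbonyl, C14 acyloxymethyl carbon, C15 methyl); the target is (6R,7R,8S,9R), 1(10)Z,4Z, with a (2R)-2-methylbutanoate. The stereochemical outcome of step 13 is a prediction from a transition-state model, not an established result.

Step 1
Reactants: 1 nerol
Product: 2 neryl 4-methoxybenzyl ether
Conditions: NaH, PMBCl, Bu4NI (cat.), THF/DMF, 0 °C → rt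
Reagents that add atoms: 4-methoxybenzyl chloride, COc1ccc(CCl)cc1
Why: Williamson etherification of the primary allylic alkoxide protects O6 as a PMB ether that should survive every step up to its oxidative release in step 11; no stereocentre is formed and the (Z)-C4=C5 bond bought with nerol is untouched.

Step 2
Reactants: 2 neryl 4-methoxybenzyl ether
Product: 4 (4Z)-6-[(4-methoxybenzyl)oxy]-4-methylhex-4-enal, via terminal epoxide 3 (not isolated)
Conditions: mCPBA, CH2Cl2, −20 °C; then H5IO6, THF/H2O, 0 °C
Reagents that add atoms: mCPBA, O=C(OO)c1cccc(Cl)c1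
Why: Prilezhaev epoxidation should select the remote, more electron-rich trisubstituted olefin (the C4=C5 bond is deactivated by the allylic ether oxygen), and periodic acid then cleaves the crude epoxide by hydration and glycol fission to the C1 aldehyde, so the racemic epoxide centre is lost again.

Step 3
Reactants: 4 (4Z)-6-[(4-methoxybenzyl)oxy]-4-methylhex-4-enal; 5 methyl acrylate
Product: 6 methyl (6Z)-3-hydroxy-8-[(4-methoxybenzyl)oxy]-6-methyl-2-methylideneoct-6-enoate (racemic)
Conditions: DABCO (1 equiv), methyl acrylate (excess), MeOH (cat.), rt, several days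
Reagents that add atoms: none
Why: Morita–Baylis–Hillman reaction (amine conjugate addition, aldol, elimination) attaches C10 and C14 to C1; the carbinol centre is formed racemic on purpose because step 4 removes it.

Step 4
Reactants: 6 racemic Morita–Baylis–Hillman adduct
Product: 7 methyl (2Z,6Z)-2-(bromomethyl)-8-[(4-methoxybenzyl)oxy]-6-methylocta-2,6-dienoate
Conditions: CBr4, PPh3, CH2Cl2, 0 °C
Reagents that add atoms: carbon tetrabromide, BrC(Br)(Br)Br
Why: Appel bromination with allylic transposition (SN2') gives the conjugated trisubstituted enoate with the C2 chain trans to the ester, which fixes the (Z)-C1=C10 geometry of the target (CH2Br, the future C9, cis to C2; ester carbon, the future C14, trans).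

Step 5
Reactants: 7 (Z)-bromomethyl enoate
Product: 8 (2Z,6Z)-2-(bromomethyl)-8-[(4-methoxybenzyl)oxy]-6-methylocta-2,6-dien-1-ol
Conditions: i-Bu2AlH (2.5 equiv), CH2Cl2, −78 °C; aq. potassium sodium tartrate
Reagents that add atoms: none
Why: i-Bu2AlH reduces the enoate in 1,2-fashion at −78 °C faster than it attacks the allylic bromide, giving the C14 alcohol with the olefin geometry retained.

Step 6
Reactants: 8 bromo allylic alcohol; 9 (2R)-2-methylbutanoic acid
Product: 10 (2Z,6Z)-2-(bromomethyl)-8-[(4-methoxybenzyl)oxy]-6-methylocta-2,6-dien-1-yl (2R)-2-methylbutanoate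
Conditions: DIC, DMAP (5 mol%), CH2Cl2, −10 °C
Reagents that add atoms: none
Why: Steglich esterification installs the bought (R)-stereocentre of the side chain; the low temperature and the small amount of DMAP should prevent epimerisation of the α-centre and N-alkylation by the allylic bromide.

Step 7
Reactants: 10 bromo ester
Product: 11 (2Z,6Z)-2-formyl-8-[(4-methoxybenzyl)oxy]-6-methylocta-2,6-dien-1-yl (2R)-2-methylbutanoate
Conditions: NMO (3 equiv), 4 Å MS, MeCN, 0 °C → rt
Reagents that add atoms: 4-methylmorpholine N-oxide, C[N+]1([O-])CCOCC1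
Why: Ganem oxidation (SN2 displacement of bromide by the N-oxide oxygen, then base-induced fragmentation of the alkoxyammonium salt) turns C9 into the aldehyde without touching the double bond, so the formyl group should stay cis to C2.

Step 8
Reactants: 11 (Z)-enal; 12 (E)-3-(tert-butyldimethylsilyloxy)prop-1-enylboronic acid pinacol ester
Product: 14 (2Z,6Z)-2-[(1R,2S)-2-(tert-butyldimethylsilyloxy)-1-hydroxybut-3-en-1-yl]-8-[(4-methoxybenzyl)oxy]-6-methylocta-2,6-dien-1-yl (2R)-2-methylbutanoate, via (E)-γ-silyloxyallylboronate 13 (not isolated)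
Conditions: 12, [Ir(cod)(PPh2Me)2]PF6 (3 mol%, H2-activated), THF, rt; then 11, (S)-3,3'-bis(2,4,6-triisopropylphenyl)-1,1'-binaphthyl-2,2'-diyl hydrogen phosphate (5 mol%), 4 Å MS, toluene, −20 °C; aq. NaHCO3
Reagents that add atoms: none
Why: Iridium-hydride olefin isomerisation turns 12 into the (E)-enol-ether allylboronate 13, and the chiral phosphoric acid-catalysed allylboration then runs through a closed chair in which the E geometry gives the anti 8,9 relationship and the (S)-acid is expected to direct addition to the Si face of the aldehyde (the (R)-acid delivers to the Re face of aryl and alkenyl aldehydes), setting 9R and with it 8S.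

Step 9
Reactants: 14 anti homoallylic alcohol; 15 2-(bromomethyl)acrylic acid
Product: 17 C9 2-(bromomethyl)acrylate ester of 14, via 2-(bromomethyl)acryloyl chloride 16 (not isolated)
Conditions: 15, (COCl)2, DMF (cat.), CH2Cl2, 0 °C; then 14, pyridine, CH2Cl2, −20 → 0 °C
Reagents that add atoms: none
Why: O-acylation of the hindered C9 alcohol by the acid chloride (nucleophilic acyl substitution via the acylpyridinium ion) brings in C11, C12 and C13 as a 2-(bromomethyl)acrylate; no stereocentre is touched.

Step 10
Reactants: 17 diene ester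
Product: 18 (5S,6R)-3-(bromomethyl)-5-(tert-butyldimethylsilyloxy)-6-{(2Z,6Z)-8-[(4-methoxybenzyl)oxy]-6-methyl-1-[(2R)-2-methylbutanoyloxy]octa-2,6-dien-2-yl}-5,6-dihydro-2H-pyran-2-one
Conditions: second-generation Hoveyda–Grubbs catalyst (10 mol%), toluene, 80 °C, 5 mM
Reagents that add atoms: none
Why: Ring-closing olefin metathesis between the C7 vinyl group (site of initiation) and the acrylate methylene forms the C7=C11 bond of the six-membered unsaturated lactone, the trisubstituted C1=C10 and C4=C5 olefins being inert; C8 and C9 are untouched and end trans on the ring.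

Step 11
Reactants: 18 PMB-protected bromomethyl lactone
Product: 19 C6 allylic alcohol of 18
Conditions: DDQ, CH2Cl2/pH 7 buffer, 0 °C
Reagents that add atoms: none
Why: DDQ removes the PMB group by hydride abstraction and hydrolysis of the oxocarbenium ion under buffered conditions that leave the silyl ether, the esters and the allylic bromide alone.

Step 12
Reactants: 19 allylic alcohol
Product: 20 C6 (Z)-enal carrying the bromomethyl lactone
Conditions: Dess–Martin periodinane, NaHCO3, CH2Cl2, 0 °C
Reagents that add atoms: none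
Why: Buffered Dess–Martin oxidation gives the neral-type (Z)-enal without acid or base strong enough to isomerise it to the (E)-isomer; it is used at once.

Step 13
Reactants: 20 (Z)-enal carrying the bromomethyl lactone
Product: 22 bridged 9,12-lactone of the ten-membered carbocycle with free C6 hydroxyl (6R,7S,8S,9R), via allylchromium dichloride 21 (not isolated)
Conditions: CrCl2 (8 equiv), THF, rt; 20 added over 12 h by syringe pump (final 2 mM); aq. NH4Cl
Reagents that add atoms: none
Why: Two equivalents of CrCl2 reduce the C13–Br bond to the allyl trivalent-chromium species 21, which adds through C7 to the chromium-bound C6 aldehyde in a six-membered chair (Nozaki–Hiyama–Kishi/Barbier allylation of a 2-(bromomethyl)enoate, the standard reaction type for α-methylene lactones and for germacranolide macrocyclisation), shifting the double bond to C11=C13. The ten-membered carbocycle closes in a 10-exo-trig sense at the aldehyde (C=O outside the new ring), while the six-membered lactone is kept and becomes a three-atom bridge (C11–C12–O9) across C7 and C9. C7: the lactone holds C9 in the plane of the C7=C11 bond, so only the OTBS group and H of C8 differentiate the two faces, and C6 should arrive anti to OTBS, which is also the face on which the C9–C10 tether lies (7,8-trans and 7,9-cis on the lactone, as the target requires). C6: the endocyclic C7=C11 bond fixes C8 cis to C12 (an E-type allyl metal that cannot isomerise), so with C5 equatorial in the chair the C6–O/C7–C8 relationship is anti, which is the 6,7-trans arrangement of the final lactone. The step needs ring closure to beat oligomerisation (slow addition, high dilution) and chemoselectivity for the aldehyde, which CrCl2 provides since it leaves the two esters, the lactone and the silyl ether untouched.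

Step 14
Reactants: 22 bridged 9,12-lactone
Product: 23 6,12-lactone with free C9 hydroxyl and C8 silyl ether (6R,7S,8S,9R)
Conditions: camphor-10-sulfonic acid (10 mol%), CH2Cl2, rt
Reagents that add atoms: none
Why: Acid-catalysed translactonisation (intramolecular transesterification through a tetrahedral intermediate at C12) moves the acyl group from O9 to O6 because the unbridged five-membered α-methylene lactone is expected to be more stable than the bridged six-membered one; no C–O bond at a stereocentre is broken, so C6 and C9 keep their configuration.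

Step 15
Reactants: 23 C9 alcohol
Product: 24 C9 acetate with C8 silyl ether (6R,7S,8S,9R)
Conditions: Ac2O, pyridine, DMAP (cat.), CH2Cl2, 0 °C → rt
Reagents that add atoms: acetic anhydride, CC(=O)OC(C)=O
Why: Acetylation with nucleophilic catalysis by DMAP caps O9, the only free hydroxyl, which the acyl shift has just released while O8 is still silylated.

Step 16
Reactants: 24 silyl ether
Product: 25 target CNP0005248.2 (6R,7R,8S,9R)
Conditions: HF·pyridine, pyridine, THF, 0 °C → rt
Reagents that add atoms: none
Why: Fluoride-mediated desilylation under buffered, slightly acidic conditions frees O8 without base, which should avoid acetyl migration from O9 and lactone migration from O6 to O8.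

Compound list
1 | nerol, (2Z)-3,7-dimethylocta-2,6-dien-1-ol | CC(C)=CCC/C(C)=C\CO | starting material
2 | neryl 4-methoxybenzyl ether | CC(C)=CCC/C(C)=C\COCc1ccc(OC)cc1 | intermediate
3 | terminal (6,7) epoxide of 2, racemic, not isolated | CC1(C)OC1CC/C(C)=C\COCc1ccc(OC)cc1 | intermediate
4 | (4Z)-6-[(4-methoxybenzyl)oxy]-4-methylhex-4-enal (C1–C6, C15) | O=CCC/C(C)=C\COCc1ccc(OC)cc1 | intermediate
5 | methyl acrylate | C=CC(=O)OC | starting material
6 | methyl (6Z)-3-hydroxy-8-[(4-methoxybenzyl)oxy]-6-methyl-2-methylideneoct-6-enoate, racemic at the carbinol | C=C(C(=O)OC)C(O)CC/C(C)=C\COCc1ccc(OC)cc1 | intermediate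
7 | methyl (2Z,6Z)-2-(bromomethyl)-8-[(4-methoxybenzyl)oxy]-6-methylocta-2,6-dienoate | COC(=O)/C(CBr)=C/CC/C(C)=C\COCc1ccc(OC)cc1 | intermediate
8 | (2Z,6Z)-2-(bromomethyl)-8-[(4-methoxybenzyl)oxy]-6-methylocta-2,6-dien-1-ol | OC/C(CBr)=C/CC/C(C)=C\COCc1ccc(OC)cc1 | intermediate
9 | (2R)-2-methylbutanoic acid | CC[C@@H](C)C(=O)O | starting material
10 | (2Z,6Z)-2-(bromomethyl)-8-[(4-methoxybenzyl)oxy]-6-methylocta-2,6-dien-1-yl (2R)-2-methylbutanoate | CC[C@@H](C)C(=O)OC/C(CBr)=C/CC/C(C)=C\COCc1ccc(OC)cc1 | intermediate
11 | (2Z,6Z)-2-formyl-8-[(4-methoxybenzyl)oxy]-6-methylocta-2,6-dien-1-yl (2R)-2-methylbutanoate (formyl carbon = C9, cis to C2) | CC[C@@H](C)C(=O)OC/C(C=O)=C/CC/C(C)=C\COCc1ccc(OC)cc1 | intermediate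
12 | (E)-3-(tert-butyldimethylsilyloxy)prop-1-enylboronic acid pinacol ester | CC(C)(C)[Si](C)(C)OC/C=C/B1OC(C)(C)C(C)(C)O1 | starting material
13 | (E)-3-(tert-butyldimethylsilyloxy)allylboronic acid pinacol ester, not isolated | CC(C)(C)[Si](C)(C)O/C=C/CB1OC(C)(C)C(C)(C)O1 | intermediate
14 | anti homoallylic alcohol, (8S,9R): C9–OH, C8–OTBS, C7 vinyl, C14 (2R)-2-methylbutanoate, C6–OPMB, 1(10)Z,4Z | COc1ccc(COC/C=C(/C)CC/C=C(/COC(=O)[C@H](C)CC)[C@@H](O)[C@@H](O[Si](C)(C)C(C)(C)C)C=C)cc1 | intermediate
15 | 2-(bromomethyl)acrylic acid | C=C(CBr)C(=O)O | starting material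
16 | 2-(bromomethyl)acryloyl chloride, not isolated | C=C(CBr)C(Cl)=O | intermediate
17 | C9 2-(bromomethyl)acrylate of 14, (8S,9R) | COc1ccc(COC/C=C(/C)CC/C=C(/COC(=O)[C@H](C)CC)[C@@H](OC(=O)C(=C)CBr)[C@@H](O[Si](C)(C)C(C)(C)C)C=C)cc1 | intermediate
18 | (5S,6R)-3-(bromomethyl)-5-(tert-butyldimethylsilyloxy)-6-{(2Z,6Z)-8-[(4-methoxybenzyl)oxy]-6-methyl-1-[(2R)-2-methylbutanoyloxy]octa-2,6-dien-2-yl}-5,6-dihydro-2H-pyran-2-one (OTBS and side chain trans) | COc1ccc(COC/C=C(/C)CC/C=C(/COC(=O)[C@H](C)CC)[C@H]2OC(=O)C(CBr)=C[C@@H]2O[Si](C)(C)C(C)(C)C)cc1 | intermediate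
19 | C6 primary allylic alcohol of 18 (PMB removed) | OC/C=C(/C)CC/C=C(/COC(=O)[C@H](C)CC)[C@H]1OC(=O)C(CBr)=C[C@@H]1O[Si](C)(C)C(C)(C)C | intermediate
20 | C6 (Z)-enal of 19 | O=C/C=C(/C)CC/C=C(/COC(=O)[C@H](C)CC)[C@H]1OC(=O)C(CBr)=C[C@@H]1O[Si](C)(C)C(C)(C)C | intermediate
21 | allylchromium dichloride from 20 (trivalent chromium on C13), not isolated | O=C/C=C(/C)CC/C=C(/COC(=O)[C@H](C)CC)[C@H]1OC(=O)C(C[Cr](Cl)Cl)=C[C@@H]1O[Si](C)(C)C(C)(C)C | intermediate
22 | bridged 9,12-lactone: 1(10)Z,4Z ten-membered carbocycle, C6–OH, C8–OTBS, C11=C13 methylene, C14 (2R)-2-methylbutanoate, (6R,7S,8S,9R) | C=C1C(=O)O[C@@H]2/C(COC(=O)[C@H](C)CC)=C\CC/C(C)=C\[C@@H](O)[C@H]1[C@@H]2O[Si](C)(C)C(C)(C)C | intermediate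
23 | 6,12-lactone with C9–OH and C8–OTBS, (6R,7S,8S,9R) | C=C1C(=O)O[C@@H]2/C=C(/C)CC/C=C(/COC(=O)[C@H](C)CC)[C@@H](O)[C@@H](O[Si](C)(C)C(C)(C)C)[C@@H]12 | intermediate
24 | 6,12-lactone with C9–OAc and C8–OTBS, (6R,7S,8S,9R) | C=C1C(=O)O[C@@H]2/C=C(/C)CC/C=C(/COC(=O)[C@H](C)CC)[C@@H](OC(C)=O)[C@@H](O[Si](C)(C)C(C)(C)C)[C@@H]12 | intermediate
25 | CNP0005248.2: (6R,7R,8S,9R)-9-acetoxy-8-hydroxy-14-[(2R)-2-methylbutanoyloxy]germacra-1(10)Z,4Z,11(13)-trien-12,6-olide | C=C1C(=O)O[C@@H]2/C=C(/C)CC/C=C(/COC(=O)[C@H](C)CC)[C@@H](OC(C)=O)[C@@H](O)[C@@H]12 | target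

Total step count: 16. Longest linear sequence: 16 steps (from nerol; compounds 5, 9, 12 and 15 are bought).

Steps most likely to fail

Step 13 (macrocyclic allylation). The allylchromium may react with a second molecule instead of its own aldehyde (oligomerisation), may lose the C8 silyloxy group by β-elimination after metal migration to C7, or may add on the lactone face syn to the silyloxy group or through a chair with C5 axial, giving a C7 or C6 epimer. The fallback closes the same bond by an intramolecular allylboration, which needs no low-valent metal and has a tighter closed transition state. It sets out from alcohol 19: copper-catalysed borylation (B2pin2, CuCl, KOAc, DMF, rt) replaces the bromide by boron and gives the allylboronate alcohol F1; buffered Dess–Martin oxidation gives the boronate enal F2, which is heated in dilute toluene (60–80 °C, Sc(OTf)3 if needed) so that the allylboronate adds through C7 to the C6 aldehyde; mild hydrolysis of the borate returns the route at bridged lactone 22.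

Step 8 (catalytic anti-alkoxyallylboration). Addition to the hindered, α-branched (Z)-enal may be slow, which would give time for Z-to-E isomerisation of the enal and E-to-Z drift of the boronate, and the catalyst pocket may discriminate the aldehyde faces poorly; each of these erodes the anti ratio or the enantiomeric purity. The fallback uses stoichiometric reagent control and sets out from enal 11: Brown's [(E)-3-(1,3,2-dioxaborinan-2-yl)allyl]diisopinocampheylborane (from 2-allenyl-1,3,2-dioxaborinane and the Ipc2BH derived from (+)-α-pinene, THF, −78 °C; then H2O2, NaOAc) should give the anti diol F3; TBSOTf (1.0 equiv), 2,6-lutidine, CH2Cl2, −78 °C should then silylate the less hindered C8 hydroxyl next to the vinyl group, which returns the route at 14.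

Step 10 (ring-closing metathesis). Ring closure onto the electron-poor 1,1-disubstituted bromomethyl acrylate next to a bulky silyl ether may be slower than catalyst decomposition or intermolecular metathesis of the vinyl group. The fallback closes an easier disubstituted olefin first and adds C13 afterwards. It sets out from alcohol 14: acryloyl chloride, i-Pr2NEt, CH2Cl2, −20 °C gives the acrylate F4; ring-closing metathesis (second-generation Grubbs catalyst, CH2Cl2, 40 °C) gives the unsubstituted lactone F5; Morita–Baylis–Hillman hydroxymethylation at C11 (aq. formaldehyde, imidazole, THF/H2O, rt) gives the hydroxymethyl lactone F6; CBr4, PPh3, CH2Cl2, 0 °C converts F6 into 18.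

Further compounds
F1 | step 13 | allylboronate alcohol (C13–Bpin, C6–OH) | OC/C=C(/C)CC/C=C(/COC(=O)[C@H](C)CC)[C@H]1OC(=O)C(CB2OC(C)(C)C(C)(C)O2)=C[C@@H]1O[Si](C)(C)C(C)(C)C
F2 | step 13 | boronate enal (C13–Bpin, C6 aldehyde) | O=C/C=C(/C)CC/C=C(/COC(=O)[C@H](C)CC)[C@H]1OC(=O)C(CB2OC(C)(C)C(C)(C)O2)=C[C@@H]1O[Si](C)(C)C(C)(C)C
F3 | step 8 | anti diol (8S,9R), C8–OH and C9–OH free | COc1ccc(COC/C=C(/C)CC/C=C(/COC(=O)[C@H](C)CC)[C@@H](O)[C@@H](O)C=C)cc1
F4 | step 10 | C9 acrylate of 14 | COc1ccc(COC/C=C(/C)CC/C=C(/COC(=O)[C@H](C)CC)[C@@H](OC(=O)C=C)[C@@H](O[Si](C)(C)C(C)(C)C)C=C)cc1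
F5 | step 10 | 3-unsubstituted 5,6-dihydropyran-2-one | COc1ccc(COC/C=C(/C)CC/C=C(/COC(=O)[C@H](C)CC)[C@H]2OC(=O)C=C[C@@H]2O[Si](C)(C)C(C)(C)C)cc1
F6 | step 10 | 3-(hydroxymethyl)-5,6-dihydropyran-2-one | COc1ccc(COC/C=C(/C)CC/C=C(/COC(=O)[C@H](C)CC)[C@H]2OC(=O)C(CO)=C[C@@H]2O[Si](C)(C)C(C)(C)C)cc1
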